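**Plan**
- The ring is read as the dienol of cyclohexane-1,2,4,5-tetraone (quinone numbering: C1=O, C2–OH, C3–side chain, C4=O, C5–OMe, C6–H): two C–C(=O)–C(=O) units, C3–C4–C5 and C6–C1–C2, joined head to tail.
- Retrosynthesis: the 5-O-methyl and 2′-O-acetyl groups are removed, then ring bonds C2–C3 and C5–C6 are cut together. This gives a methyl 2-oxoalkanoate unit (C3–C4–C5 with the side chain) and a pyruvoyl unit (C6–C1–C2).
- The pyruvoyl unit is hung as an ester on the C-2′ oxygen of the side chain. This O–C2 bond is absent from the target, puts C2 within five-ring reach of C3, enforces crossed coupling, and is cleaved in the ring-forming event, which frees the 2′-OH.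
- Forward: C3 + C12 gives the C15 epoxide and a propargyl unit completes the C18 chain. Both 2-oxo acid units are carried as 2-methylene esters and unveiled by one ozonolysis; a base cascade then builds the quinone ring, followed by acetylation and 5-O-methylation.
- Stereochemistry: the single (R) centre comes from (R)-epichlorohydrin; no bond to it is made or broken afterwards.

Key step: step 6

Remark: the centre is read as (R) from the SMILES; compounds 13 to 15 are drawn as one of two equivalent dienol tautomers of the dihydroxyquinone, so 5-O-methylation gives the same compound from either.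

**Step 1**
Reactants: 1 (R)-epichlorohydrin [(2R)-2-(chloromethyl)oxirane]; 2 dodecylmagnesium bromide
Product: 4 (2R)-2-tridecyloxirane, via chlorohydrin 3 (not isolated)
Conditions: CuI (10 mol%), THF, −40 to 0 °C; then NaOH, MeOH/H2O, rt
Reagents that add atoms: dodecylmagnesium bromide, CCCCCCCCCCCC[Mg]Br
Why: Copper-catalysed Grignard opening of the epoxide at its unsubstituted carbon, then base-induced closure of the chlorohydrin (intramolecular Williamson etherification), should carry the (R) centre of 1 into 4 untouched.

**Step 2**
Reactants: 4 (2R)-2-tridecyloxirane; 5 1-(trimethylsilyl)propyne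
Product: 7 (5R)-octadec-1-yn-5-ol, via silyl alkynol 6 (not isolated)
Conditions: 5, n-BuLi, THF, −78 to −20 °C; then 4, −78 °C to rt; then MeOH, K2CO3, rt; aqueous work-up
Reagents that add atoms: 1-(trimethylsilyl)propyne, CC#C[Si](C)(C)C
Why: The propargylic lithium reagent should open the terminal epoxide at CH2 (SN2 epoxide opening, the silyl group blocking the allenyl terminus), and K2CO3/MeOH then removes the alkynyl silyl group (protodesilylation); the carbinol centre is a spectator.

**Step 3**
Reactants: 7 (5R)-octadec-1-yn-5-ol; 8 methacryloyl chloride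
Product: 9 (5R)-octadec-1-yn-5-yl 2-methylprop-2-enoate
Conditions: Et3N, DMAP (cat.), CH2Cl2, 0 °C to rt
Reagents that add atoms: methacryloyl chloride, CC(=C)C(Cl)=O
Why: DMAP-catalysed acylation of the secondary alcohol with an acid chloride; the methacrylate is a robust latent pyruvate ester and prevents lactonisation in step 4.

**Step 4**
Reactants: 9 (5R)-octadec-1-yn-5-yl 2-methylprop-2-enoate
Product: 10 methyl (5R)-2-methylidene-5-[(2-methylprop-2-enoyl)oxy]octadecanoate
Conditions: Pd(OAc)2 (1 mol%), 2-(diphenylphosphino)pyridine (20 mol%), CH3SO3H (20 mol%), CO (20 bar), MeOH, 50 °C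
Reagents that add atoms: carbon monoxide, [C-]#[O+]; methanol, CO
Why: Palladium/2-pyridylphosphine/acid-catalysed Markovnikov hydromethoxycarbonylation of a terminal alkyne should give the branched 2-substituted acrylate, the methacrylate C=C being inert under these alkyne-selective conditions.

**Step 5**
Reactants: 10 methyl (5R)-2-methylidene-5-[(2-methylprop-2-enoyl)oxy]octadecanoate
Product: 11 methyl (5R)-2-oxo-5-[(2-oxopropanoyl)oxy]octadecanoate
Conditions: O3, CH2Cl2, −78 °C; then Me2S, −78 °C to rt
Reagents that add atoms: ozone, [O-][O+]=O
Why: Ozonolysis with reductive work-up should cleave both 1,1-disubstituted acrylate C=C bonds, turning each 2-methylene ester into a 2-oxo ester; nothing else in 10 is oxidisable.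

**Step 6**
Reactants: 11 methyl (5R)-2-oxo-5-[(2-oxopropanoyl)oxy]octadecanoate
Product: 13 2,5-dihydroxy-3-[(2R)-2-hydroxypentadecyl]cyclohexa-2,5-diene-1,4-dione, via triketone ester 12 (not isolated)
Conditions: LiN(SiMe3)2 (4 equiv), THF (0.02 M), slow addition of 11 to the base at −78 °C, then to rt; 1 M HCl, 0 °C
Reagents that add atoms: none
Why: Proposed new method: inverse addition to excess LiN(SiMe3)2 should deprotonate both the C-3 methylene of the 2-oxo ester and the pyruvoyl methyl, which masks both ketones as enolates against aldol addition; the C-3 enolate carbon then attacks the pyruvoyl ester carbonyl (5-exo-trig, five-membered tetrahedral intermediate) and expels the side-chain alkoxide, an O-to-C acyl transfer of Baker–Venkataraman type that joins the chain-bearing ring carbon to the C–OH carbon and gives 12 as its enolate. The pyruvoyl methyl enolate of 12 then closes the ring by Dieckmann condensation on the methyl ester (6-exo-trig), joining the ring CH carbon to the carbon that later carries OMe, and the cyclohexane-1,2,4,5-tetraone so formed enolises to the doubly vinylogous carboxylate dianion of the 2,5-dihydroxy-1,4-benzoquinone, the thermodynamic sink for both Claisen steps. The closest known reaction types are the base-induced head-to-tail self-condensation of 2-oxo esters to 3,6-dialkyl-2,5-dihydroxybenzoquinones and the enzymatic coupling of two 2-oxo acids to terphenylquinones, while a crossed, ester-tethered version has not been shown. No stereocentre is created, and the C-2′ centre is not acidic under the conditions and keeps its (R) configuration. The step needs crossed coupling of two different 2-oxo acid units and Claisen in preference to aldol reactivity: the first is secured by the ester tether through the side-chain oxygen (intramolecular five-ring transition state, high dilution), the second by bis-enolisation and by the irreversible deprotonation of each 1,3-dicarbonyl product.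

**Step 7**
Reactants: 13 2,5-dihydroxy-3-[(2R)-2-hydroxypentadecyl]cyclohexa-2,5-diene-1,4-dione
Product: 15 (2R)-1-(2,5-dihydroxy-3,6-dioxocyclohexa-1,4-dien-1-yl)pentadecan-2-yl acetate, via triacetate 14 (not isolated)
Conditions: Ac2O, pyridine, DMAP (cat.), CH2Cl2, 0 °C; then H2O, rt; dilute HCl wash
Reagents that add atoms: acetic anhydride, CC(=O)OC(C)=O
Why: Exhaustive O-acetylation followed by hydrolysis of the two quinone enol acetates, which are vinylogous mixed anhydrides and far more labile than the secondary alkyl acetate, should leave the acetyl group only on the side-chain oxygen.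

**Step 8**
Reactants: 15 (2R)-1-(2,5-dihydroxy-3,6-dioxocyclohexa-1,4-dien-1-yl)pentadecan-2-yl acetate
Product: 16 (2R)-1-(2-hydroxy-5-methoxy-3,6-dioxocyclohexa-1,4-dien-1-yl)pentadecan-2-yl acetate (target)
Conditions: MeOH, H2SO4 (cat.), 3 Å molecular sieves, rt
Reagents that add atoms: methanol, CO
Why: Acid-catalysed vinylogous Fischer esterification (addition–elimination of methanol on the protonated quinone) should occur at the unhindered C-5 flanked by C-6–H and not at C-2 flanked by the side chain, the known regiochemistry of substitution in 3-alkyl-2,5-dihydroxy-1,4-benzoquinones, while the acetate keeps the 2′-oxygen from closing onto C-2.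

**Compound list**
1 | (R)-epichlorohydrin, (2R)-2-(chloromethyl)oxirane | ClC[C@H]1CO1 | starting material
2 | dodecylmagnesium bromide | CCCCCCCCCCCC[Mg]Br | starting material
3 | (2R)-1-chloropentadecan-2-ol | CCCCCCCCCCCCC[C@H](CCl)O | intermediate
4 | (2R)-2-tridecyloxirane | CCCCCCCCCCCCC[C@@H]1CO1 | intermediate
5 | 1-(trimethylsilyl)propyne | CC#C[Si](C)(C)C | starting material
6 | (5R)-1-(trimethylsilyl)octadec-1-yn-5-ol | CCCCCCCCCCCCC[C@H](CCC#C[Si](C)(C)C)O | intermediate
7 | (5R)-octadec-1-yn-5-ol | CCCCCCCCCCCCC[C@H](CCC#C)O | intermediate
8 | methacryloyl chloride | CC(=C)C(Cl)=O | starting material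
9 | (5R)-octadec-1-yn-5-yl 2-methylprop-2-enoate | CCCCCCCCCCCCC[C@H](CCC#C)OC(=O)C(C)=C | intermediate
10 | methyl (5R)-2-methylidene-5-[(2-methylprop-2-enoyl)oxy]octadecanoate | CCCCCCCCCCCCC[C@H](CCC(=C)C(=O)OC)OC(=O)C(C)=C | intermediate
11 | methyl (5R)-2-oxo-5-[(2-oxopropanoyl)oxy]octadecanoate | CCCCCCCCCCCCC[C@H](CCC(=O)C(=O)OC)OC(=O)C(C)=O | intermediate
12 | methyl 3-[(2R)-2-hydroxypentadecyl]-2,4,5-trioxohexanoate | CCCCCCCCCCCCC[C@H](CC(C(=O)C(=O)OC)C(=O)C(C)=O)O | intermediate
13 | 2,5-dihydroxy-3-[(2R)-2-hydroxypentadecyl]cyclohexa-2,5-diene-1,4-dione | CCCCCCCCCCCCC[C@H](CC1=C(O)C(=O)C=C(O)C1=O)O | intermediate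
14 | (2R)-1-[2,5-bis(acetyloxy)-3,6-dioxocyclohexa-1,4-dien-1-yl]pentadecan-2-yl acetate | CCCCCCCCCCCCC[C@H](CC1=C(OC(C)=O)C(=O)C=C(OC(C)=O)C1=O)OC(C)=O | intermediate
15 | (2R)-1-(2,5-dihydroxy-3,6-dioxocyclohexa-1,4-dien-1-yl)pentadecan-2-yl acetate | CCCCCCCCCCCCC[C@H](CC1=C(O)C(=O)C=C(O)C1=O)OC(C)=O | intermediate
16 | (2R)-1-(2-hydroxy-5-methoxy-3,6-dioxocyclohexa-1,4-dien-1-yl)pentadecan-2-yl acetate | CCCCCCCCCCCCC[C@H](CC1=C(O)C(=O)C=C(OC)C1=O)OC(C)=O | target

**Step count**
Total steps: 8. Longest linear sequence: 8 steps (1 to 16).

**Steps most likely to fail**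

Step 6 (proposed new method). Aldol addition of the C-3 enolate to the pyruvoyl ketone with lactonisation of the aldolate onto the methyl ester, 3-exo displacement of the pyruvate by the enolate, or intermolecular condensation may outrun the five-ring acyl transfer. The fallback uses known chemistry, sets out from epoxide 4 and comes back at 13. 1,2,4,5-Tetramethoxybenzene is lithiated with n-BuLi in THF and the aryllithium opens 4 at its CH2 terminus in the presence of BF3·OEt2 to give (2R)-1-(2,3,5,6-tetramethoxyphenyl)pentadecan-2-ol F1. Oxidative demethylation with (NH4)2Ce(NO3)6 in MeCN/H2O at 0 °C should give 3-[(2R)-2-hydroxypentadecyl]-2,5-dimethoxycyclohexa-2,5-diene-1,4-dione F2. Hydrolysis of both vinylogous ester groups with aqueous NaOH and acidification returns to 13, after which steps 7 and 8 follow unchanged.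

Step 8. Acid-catalysed methanolysis of the side-chain acetate may compete with the etherification, the freed 2′-hydroxyl may then close onto C-2, and discrimination between the two ring hydroxyls may be incomplete. The fallback sets out from 15 and comes back at 16. Both hydroxyl groups are methylated with dimethyl sulfate and K2CO3 in acetone to give (2R)-1-(2,5-dimethoxy-3,6-dioxocyclohexa-1,4-dien-1-yl)pentadecan-2-yl acetate F3. The methoxy group at C-2, twisted out of conjugation by the neighbouring side chain, is then hydrolysed selectively with 70% HClO4 in dioxane at room temperature, the established way to 3-alkyl-2-hydroxy-5-methoxybenzoquinones, which gives 16.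

Step 7. While triol 13 is worked up and handled, its free 2′-hydroxyl may add to C-2 of the quinone and lose water (closure to a dihydrofuran-fused quinone), and pyridine may add to the acetylated quinone. The fallback sets out from 11 and comes back at 15. The trianion generated in step 6 is not protonated but treated at 0 °C with excess acetic anhydride in the same flask, which should give triacetate 14 directly; hydrolysis with water/pyridine as in step 7 then gives 15. No new compound is made on this way (F0).

**Further compounds**
F1 | step 6 | (2R)-1-(2,3,5,6-tetramethoxyphenyl)pentadecan-2-ol | CCCCCCCCCCCCC[C@H](Cc1c(OC)c(OC)cc(OC)c1OC)O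
F2 | step 6 | 3-[(2R)-2-hydroxypentadecyl]-2,5-dimethoxycyclohexa-2,5-diene-1,4-dione | CCCCCCCCCCCCC[C@H](CC1=C(OC)C(=O)C=C(OC)C1=O)O
F3 | step 8 | (2R)-1-(2,5-dimethoxy-3,6-dioxocyclohexa-1,4-dien-1-yl)pentadecan-2-yl acetate | CCCCCCCCCCCCC[C@H](CC1=C(OC)C(=O)C=C(OC)C1=O)OC(C)=O
F0 | step 7 | none | none
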